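**Retrosynthetic overview**

1. Pyran ring last: chromene C3=C4 by ring-closing metathesis of aryl tert-allyl ether 26; O1–C2 and the C2 stereocentre by Pd-catalysed asymmetric allylic etherification of the symmetric 2-vinylresorcinol 25 with (Z)-allylic carbonate 20.
2. Side chain: 20 from vinylcyclohexene 14 by hydroboration and B-alkyl Suzuki coupling with (Z)-3-iodobut-2-en-1-ol 17; the vinyl group comes from the ester carbon of 11.
3. Cyclohexene ring first (ring locants as in the target name: C1 quaternary, C2 CH–CH3, C3 =C–CH3, C4 =CH). C1 and C3 both flank C2, so with C2 as a ketone and the side-chain carbon on C1 as an ester, C1 and C3 are the α and α′ carbons of ethyl 2-methyl-3-oxopentanoate and C6–C5–C4 is acrolein. One flask then makes C1–C6 (enantioselective, stereoconvergent Michael addition) and C3=C4 (aldol condensation).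
4. The C2 ketone becomes the C2 methyl stereocentre by MeCeCl2 addition, oxidative 1,3-transposition, CBS reduction and a suprafacial diazene retro-ene that returns the double bond to C3=C4.
5. Ring order: cyclohexene (step 1), arene substituents (steps 12–15, separate branch), pyran (step 17).

Key step: step 1

Assumption (chemistry): the sense of induction of the cinchona catalyst in step 1 is taken from the published models for this substrate class. The catalyst exists in pseudo-enantiomeric form, and the other form would be used, with nothing else changed, if the first run showed the opposite sense. The ligand in step 16 exists in both mirror-image forms, and a first run settles the choice.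

**Route**

Step 1
Reactants: 1 ethyl 2-methyl-3-oxopentanoate (racemic); 2 acrolein (prop-2-enal)
Product: 5 ethyl (1R)-1,3-dimethyl-2-oxocyclohex-3-ene-1-carboxylate, via Michael adduct 3 (not isolated), via aldol adduct 4 (not isolated)
Conditions: 9-O-(9-phenanthryl)cupreidine (10 mol%), CH2Cl2, −25 °C; then solvent exchange to toluene, TsOH·H2O (20 mol%), 4 Å MS, 80 °C
Reagents that add atoms: none
Why: The quinuclidine nitrogen of the catalyst deprotonates the single doubly activated C–H of 1 and holds the enolate as an ion pair while the 6′-OH hydrogen-bonds acrolein, so conjugate addition through one enolate face forms the C1–C6 bond and the quaternary centre (R) under catalyst control; because 1 racemises through its enol, both enantiomers are funnelled into one enantiomer of 3. Acid then enolises the ethyl ketone toward its CH2 group and this enol attacks the tethered aldehyde in a 6-(enolendo)-exo-trig aldol addition, and loss of water from 4 gives the conjugated C3=C4 double bond. The closest known reaction types are the cinchona-catalysed Michael addition of α-substituted β-keto esters to enals and the Robinson-type aldol condensation of δ-keto aldehydes. The step needs 1,4- over 1,2-addition and C- over O-alkylation, which the soft, stabilised β-keto ester enolate secures, and closure through the α′-carbon, which is the only way to a six-membered ring (the alternatives are four-membered). The two extra stereocentres of 4 are lost on dehydration, so the quaternary carbon is the only stereocentre of 5.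

Step 2
Reactants: 5 ethyl (1R)-1,3-dimethyl-2-oxocyclohex-3-ene-1-carboxylate
Product: 6 ethyl (1R,2RS)-2-hydroxy-1,2,3-trimethylcyclohex-3-ene-1-carboxylate (both C2 epimers)
Conditions: MeLi, CeCl3, THF, −78 °C; aq. NH4Cl
Reagents that add atoms: methyllithium, [Li]C
Why: Organocerium 1,2-addition: the weakly basic, oxophilic MeCeCl2 should add only to the enone carbonyl and leave the neopentyl ester untouched at −78 °C; the new carbinol centre is formed as a mixture that step 3 erases.

Step 3
Reactants: 6 ethyl (1R,2RS)-2-hydroxy-1,2,3-trimethylcyclohex-3-ene-1-carboxylate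
Product: 7 ethyl (1R)-1,2,3-trimethyl-4-oxocyclohex-2-ene-1-carboxylate
Conditions: pyridinium chlorochromate [C5H5NH][CrO3Cl], 4 Å MS, CH2Cl2, rt
Reagents that add atoms: pyridinium chlorochromate, [O-][Cr](=O)(=O)Cl.c1cc[nH+]cc1
Why: Dauben–Michno oxidative 1,3-transposition: the chromate ester of the tertiary allylic alcohol should undergo [3,3] shift to C4 and be oxidised there, which fixes the new methyl group on C2 and converges both epimers of 6 to one enone.

Step 4
Reactants: 7 ethyl (1R)-1,2,3-trimethyl-4-oxocyclohex-2-ene-1-carboxylate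
Product: 8 ethyl (1R,4R)-4-hydroxy-1,2,3-trimethylcyclohex-2-ene-1-carboxylate
Conditions: (S)-2-methyl-CBS-oxazaborolidine (20 mol%), catecholborane, toluene, −78 °C; MeOH, then aq. NaOH
Reagents that add atoms: none
Why: Corey–Bakshi–Shibata reduction: the oxazaborolidine binds the carbonyl anti to the α-substituted alkenyl (large) group and delivers hydride to one face, so the 4R carbinol is set by the catalyst independently of the distant quaternary centre, and material derived from any minor enantiomer of 7 becomes a separable diastereomer.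

Step 5
Reactants: 8 ethyl (1R,4R)-4-hydroxy-1,2,3-trimethylcyclohex-2-ene-1-carboxylate
Product: 11 ethyl (1R,2R)-1,2,3-trimethylcyclohex-3-ene-1-carboxylate, via sulfonyl hydrazide 9 (not isolated), via allylic diazene 10 (not isolated)
Conditions: 2-nitrobenzenesulfonohydrazide, PPh3, DEAD, THF, −30 °C; then 23 °C
Reagents that add atoms: none
Why: Myers reductive allylic transposition: Mitsunobu displacement inverts C4, loss of sulfinic acid gives the monoalkyl diazene, and its retro-ene loss of N2 hands hydrogen to C2 on the face of the C4–N bond, which returns the double bond to C3=C4 and sets C2–H anti to the original hydroxyl, that is, the C1 and C2 methyl groups cis.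

Step 6
Reactants: 11 ethyl (1R,2R)-1,2,3-trimethylcyclohex-3-ene-1-carboxylate
Product: 12 [(1R,2R)-1,2,3-trimethylcyclohex-3-en-1-yl]methanol
Conditions: LiAlH4, Et2O, 0 °C; Fieser work-up
Reagents that add atoms: none
Why: Hydride reduction of an ester to the primary alcohol; the isolated trisubstituted alkene and both stereocentres are not touched.

Step 7
Reactants: 12 [(1R,2R)-1,2,3-trimethylcyclohex-3-en-1-yl]methanol
Product: 13 (1R,2R)-1,2,3-trimethylcyclohex-3-ene-1-carbaldehyde
Conditions: Dess–Martin periodinane, NaHCO3, CH2Cl2, rt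
Reagents that add atoms: none
Why: Dess–Martin oxidation of a neopentyl alcohol; the aldehyde has no α-hydrogen, so it cannot epimerise or enolise.

Step 8
Reactants: 13 (1R,2R)-1,2,3-trimethylcyclohex-3-ene-1-carbaldehyde
Product: 14 (5S,6R)-5-ethenyl-1,5,6-trimethylcyclohex-1-ene
Conditions: Ph3PCH3Br, KOtBu, THF, 0 °C to rt
Reagents that add atoms: methyltriphenylphosphonium bromide, C[P+](c1ccccc1)(c1ccccc1)c1ccccc1.[Br-]
Why: Wittig methylenation with the unhindered, non-stabilised ylide, which should reach even an α-quaternary aldehyde; no stereocentre is involved.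

Step 9
Reactants: 15 but-2-yn-1-ol
Product: 17 (2Z)-3-iodobut-2-en-1-ol, via vinylalanate 16 (not isolated)
Conditions: NaAlH2(OCH2CH2OMe)2, THF, 0 °C to rt; then I2, −78 to 0 °C
Reagents that add atoms: iodine, II
Why: Alkoxide-directed trans-hydroalumination of a propargylic alcohol gives the five-membered oxaaluminacycle with aluminium on C3, and iodinolysis with retention gives the Z-iodide (iodine cis to CH2OH).

Step 10
Reactants: 14 (5S,6R)-5-ethenyl-1,5,6-trimethylcyclohex-1-ene; 17 (2Z)-3-iodobut-2-en-1-ol
Product: 19 (2Z)-3-methyl-5-[(1S,2S)-1,2,3-trimethylcyclohex-3-en-1-yl]pent-2-en-1-ol, via alkylborane 18 (not isolated)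
Conditions: 9-BBN dimer, THF, rt; then 17, PdCl2(dppf) (5 mol%), AsPh3, Cs2CO3, DMF/H2O, rt
Reagents that add atoms: none
Why: 9-BBN hydroborates the monosubstituted vinyl group (anti-Markovnikov) far faster than the trisubstituted ring alkene, and the B-alkyl Suzuki–Miyaura coupling joins the primary alkylborane to the vinyl iodide with retention of the alkene geometry.

Step 11
Reactants: 19 (2Z)-3-methyl-5-[(1S,2S)-1,2,3-trimethylcyclohex-3-en-1-yl]pent-2-en-1-ol
Product: 20 methyl (2Z)-3-methyl-5-[(1S,2S)-1,2,3-trimethylcyclohex-3-en-1-yl]pent-2-en-1-yl carbonate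
Conditions: ClCO2Me, pyridine, CH2Cl2, 0 °C
Reagents that add atoms: methyl chloroformate, COC(=O)Cl
Why: Acylation of a primary allylic alcohol to the carbonate, the standard leaving group for the allylic substitution of step 16.

Step 12
Reactants: 21 1,2,3-trimethoxybenzene
Product: 22 1,5-dibromo-2,3,4-trimethoxybenzene
Conditions: NBS (2.1 equiv), MeCN, rt
Reagents that add atoms: N-bromosuccinimide, O=C1CCC(=O)N1Br
Why: Electrophilic aromatic bromination: each bromine should enter ortho and para to the outer methoxy groups (C4, then C6), the position para to the twisted central methoxy group being the least activated.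

Step 13
Reactants: 22 1,5-dibromo-2,3,4-trimethoxybenzene
Product: 23 4,5,6-trimethoxybenzene-1,3-diol
Conditions: Pd2(dba)3 (2 mol%), tBuXPhos (8 mol%), KOH, 1,4-dioxane/H2O, 100 °C; then aq. HCl, under argon
Reagents that add atoms: potassium hydroxide, [K+].[OH-]
Why: Pd-catalysed hydroxylation of aryl bromides with KOH (Buchwald-type C–O coupling), run twice on the same ring; the electron-rich diol is handled without air.

Step 14
Reactants: 23 4,5,6-trimethoxybenzene-1,3-diol
Product: 24 2-iodo-4,5,6-trimethoxybenzene-1,3-diol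
Conditions: NIS (1.0 equiv), CH2Cl2, 0 °C
Reagents that add atoms: N-iodosuccinimide, O=C1CCC(=O)N1I
Why: Electrophilic aromatic iodination at the only unsubstituted ring carbon, which lies between the two hydroxyl groups and is the most activated position.

Step 15
Reactants: 24 2-iodo-4,5,6-trimethoxybenzene-1,3-diol
Product: 25 2-ethenyl-4,5,6-trimethoxybenzene-1,3-diol
Conditions: vinylboronic acid pinacol ester, PdCl2(dppf) (5 mol%), K2CO3, 1,4-dioxane/H2O, 80 °C
Reagents that add atoms: 4,4,5,5-tetramethyl-2-vinyl-1,3,2-dioxaborolane, C=CB1OC(C)(C)C(C)(C)O1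
Why: Suzuki–Miyaura vinylation of an aryl iodide, which tolerates free phenols; the product keeps its mirror symmetry, so either hydroxyl can react in step 16.

Step 16
Reactants: 20 methyl (2Z)-3-methyl-5-[(1S,2S)-1,2,3-trimethylcyclohex-3-en-1-yl]pent-2-en-1-yl carbonate; 25 2-ethenyl-4,5,6-trimethoxybenzene-1,3-diol (3 equiv, excess recovered)
Product: 26 2-ethenyl-4,5,6-trimethoxy-3-({(3R)-3-methyl-5-[(1S,2S)-1,2,3-trimethylcyclohex-3-en-1-yl]pent-1-en-3-yl}oxy)phenol
Conditions: Pd2(dba)3·CHCl3 (2.5 mol%), DACH-phenyl Trost ligand (7.5 mol%) as the enantiomer that leads to the 3R ether, CH2Cl2, rt; stopped at full conversion of 20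
Reagents that add atoms: none
Why: Tsuji–Trost asymmetric allylic etherification: zerovalent palladium ionises the carbonate to a 1,1-disubstituted π-allyl complex, the phenoxide attacks its more substituted terminus, and the chiral pocket of the ligand selects the allyl face, so the tertiary ether centre (R) is set by the catalyst and not by the distant ring stereocentres.

Step 17
Reactants: 26 2-ethenyl-4,5,6-trimethoxy-3-({(3R)-3-methyl-5-[(1S,2S)-1,2,3-trimethylcyclohex-3-en-1-yl]pent-1-en-3-yl}oxy)phenol
Product: 27 (2R)-6,7,8-trimethoxy-2-methyl-2-{2-[(1S,2S)-1,2,3-trimethylcyclohex-3-en-1-yl]ethyl}-2H-chromen-5-ol (target)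
Conditions: second-generation Grubbs catalyst (5 mol%), CH2Cl2, 40 °C
Reagents that add atoms: none
Why: Ring-closing metathesis of the two monosubstituted alkenes closes the six-membered pyran ring as its cis alkene with loss of ethene; the trisubstituted ring alkene is unreactive, and the C–O bond at the stereocentre is not touched, so its configuration is kept.

**Compound list**

1 | ethyl 2-methyl-3-oxopentanoate (racemic) | CCC(=O)C(C)C(=O)OCC | starting material
2 | acrolein | C=CC=O | starting material
3 | ethyl (2R)-2-methyl-3-oxo-2-(3-oxopropyl)pentanoate | CCOC(=O)[C@](C)(CCC=O)C(=O)CC | intermediate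
4 | ethyl (1R)-4-hydroxy-1,3-dimethyl-2-oxocyclohexane-1-carboxylate (mixture at C3 and C4) | CCOC(=O)[C@]1(C)CCC(O)C(C)C1=O | intermediate
5 | ethyl (1R)-1,3-dimethyl-2-oxocyclohex-3-ene-1-carboxylate | CCOC(=O)[C@]1(C)CCC=C(C)C1=O | intermediate
6 | ethyl (1R,2RS)-2-hydroxy-1,2,3-trimethylcyclohex-3-ene-1-carboxylate | CCOC(=O)[C@]1(C)CCC=C(C)C1(C)O | intermediate
7 | ethyl (1R)-1,2,3-trimethyl-4-oxocyclohex-2-ene-1-carboxylate | CCOC(=O)[C@]1(C)CCC(=O)C(C)=C1C | intermediate
8 | ethyl (1R,4R)-4-hydroxy-1,2,3-trimethylcyclohex-2-ene-1-carboxylate | CCOC(=O)[C@]1(C)CC[C@@H](O)C(C)=C1C | intermediate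
9 | ethyl (1R,4S)-1,2,3-trimethyl-4-[1-(2-nitrobenzenesulfonyl)hydrazinyl]cyclohex-2-ene-1-carboxylate | CCOC(=O)[C@]1(C)CC[C@H](N(N)S(=O)(=O)c2ccccc2[N+](=O)[O-])C(C)=C1C | intermediate
10 | ethyl (1R,4S)-4-diazenyl-1,2,3-trimethylcyclohex-2-ene-1-carboxylate | CCOC(=O)[C@]1(C)CC[C@H](N=N)C(C)=C1C | intermediate
11 | ethyl (1R,2R)-1,2,3-trimethylcyclohex-3-ene-1-carboxylate | CCOC(=O)[C@]1(C)CCC=C(C)[C@H]1C | intermediate
12 | [(1R,2R)-1,2,3-trimethylcyclohex-3-en-1-yl]methanol | OC[C@]1(C)CCC=C(C)[C@H]1C | intermediate
13 | (1R,2R)-1,2,3-trimethylcyclohex-3-ene-1-carbaldehyde | O=C[C@]1(C)CCC=C(C)[C@H]1C | intermediate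
14 | (5S,6R)-5-ethenyl-1,5,6-trimethylcyclohex-1-ene | C=C[C@]1(C)CCC=C(C)[C@H]1C | intermediate
15 | but-2-yn-1-ol | CC#CCO | starting material
16 | sodium 2,2-bis(2-methoxyethoxy)-3-methyl-2,5-dihydro-1,2-oxaaluminol-2-uide (cyclic vinylalanate) | CC1=CCO[Al-]1(OCCOC)OCCOC.[Na+] | intermediate
17 | (2Z)-3-iodobut-2-en-1-ol | OC/C=C(C)\I | intermediate
18 | 9-{2-[(1R,2S)-1,2,3-trimethylcyclohex-3-en-1-yl]ethyl}-9-borabicyclo[3.3.1]nonane | B1(CC[C@]2(C)CCC=C(C)[C@H]2C)C3CCCC1CCC3 | intermediate
19 | (2Z)-3-methyl-5-[(1S,2S)-1,2,3-trimethylcyclohex-3-en-1-yl]pent-2-en-1-ol | OC/C=C(C)\CC[C@]1(C)CCC=C(C)[C@H]1C | intermediate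
20 | methyl (2Z)-3-methyl-5-[(1S,2S)-1,2,3-trimethylcyclohex-3-en-1-yl]pent-2-en-1-yl carbonate | COC(=O)OC/C=C(C)\CC[C@]1(C)CCC=C(C)[C@H]1C | intermediate
21 | 1,2,3-trimethoxybenzene | COc1cccc(OC)c1OC | starting material
22 | 1,5-dibromo-2,3,4-trimethoxybenzene | COc1c(Br)cc(Br)c(OC)c1OC | intermediate
23 | 4,5,6-trimethoxybenzene-1,3-diol | COc1c(O)cc(O)c(OC)c1OC | intermediate
24 | 2-iodo-4,5,6-trimethoxybenzene-1,3-diol | COc1c(O)c(I)c(O)c(OC)c1OC | intermediate
25 | 2-ethenyl-4,5,6-trimethoxybenzene-1,3-diol | COc1c(O)c(C=C)c(O)c(OC)c1OC | intermediate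
26 | 2-ethenyl-4,5,6-trimethoxy-3-({(3R)-3-methyl-5-[(1S,2S)-1,2,3-trimethylcyclohex-3-en-1-yl]pent-1-en-3-yl}oxy)phenol | COc1c(O)c(C=C)c(O[C@](C)(CC[C@]2(C)CCC=C(C)[C@H]2C)C=C)c(OC)c1OC | intermediate
27 | (2R)-6,7,8-trimethoxy-2-methyl-2-{2-[(1S,2S)-1,2,3-trimethylcyclohex-3-en-1-yl]ethyl}-2H-chromen-5-ol | COc1c(O)c2c(c(OC)c1OC)O[C@](C)(CC[C@]1(C)CCC=C(C)[C@H]1C)C=C2 | target

**Step count**

Total: 17 steps. Longest linear sequence: 12 steps (steps 1–8, 10, 11, 16, 17). Step 9 and steps 12–15 are side branches.

**Three steps most likely to fail**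

Step 16. The phenol oxygen carries two ortho substituents, so its attack on the more substituted allyl terminus may be slowed; linear ether formation, weak facial selection, or re-ionisation of the product ether could then take over. The fallback sets out from 19 and 23 and comes back at 27. Alcohol 19 is oxidised with MnO2 to (2Z)-3-methyl-5-[(1S,2S)-1,2,3-trimethylcyclohex-3-en-1-yl]pent-2-enal F1. F1 is condensed with resorcinol 23 (ethylenediammonium diacetate, toluene, reflux) by Knoevenagel-type condensation at the only free ring carbon followed by oxa-6π electrocyclisation. This builds the pyran ring with no control at C2, so 27 would form beside its C2 epimer, (2S)-6,7,8-trimethoxy-2-methyl-2-{2-[(1S,2S)-1,2,3-trimethylcyclohex-3-en-1-yl]ethyl}-2H-chromen-5-ol F2. The two are diastereomers and would have to be separated by preparative HPLC.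

Step 5. The Mitsunobu displacement at a carbinol next to a fully substituted alkene carbon may stall or drift to elimination, so that the diazene never forms. The fallback sets out from 5 and comes back at 12. The ketone of 5 is methylenated (Zn, CH2Br2, TiCl4) to ethyl (1R)-1,3-dimethyl-2-methylidenecyclohex-3-ene-1-carboxylate F3, and LiAlH4 gives [(1R)-1,3-dimethyl-2-methylidenecyclohex-3-en-1-yl]methanol F4. Hydroxyl-directed hydrogenation with [Ir(cod)(PCy3)(py)]PF6 (H2, 1 atm, CH2Cl2, stopped after one equivalent) should add hydrogen to the exocyclic double bond from the face of the CH2OH group, giving 12 with the two methyl groups cis. Its own risk is over-reduction of the conjugated diene.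

Step 1. Facial discrimination of the acyclic enolate by the catalyst may be low, or acrolein may oligomerise before it is captured. The fallback sets out from 1 and 2 and comes back at 8. The annulation is run without a chiral catalyst (Et3N cat., then TsOH, toluene, 80 °C) and gives, through racemic ethyl 2-methyl-3-oxo-2-(3-oxopropyl)pentanoate F5 and racemic ethyl 4-hydroxy-1,3-dimethyl-2-oxocyclohexane-1-carboxylate F6, racemic ethyl 1,3-dimethyl-2-oxocyclohex-3-ene-1-carboxylate F7. The conditions of steps 2 and 3 then give racemic ethyl 2-hydroxy-1,2,3-trimethylcyclohex-3-ene-1-carboxylate F8 and racemic ethyl 1,2,3-trimethyl-4-oxocyclohex-2-ene-1-carboxylate F9. The CBS reduction of step 4 then acts as a reagent-controlled divergent reaction on the racemate: both enantiomers of F9 are reduced to the 4R alcohol, so 8 forms beside its diastereomer ethyl (1S,4R)-4-hydroxy-1,2,3-trimethylcyclohex-2-ene-1-carboxylate F10, which is removed by chromatography.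

**Further compounds**

F1 | step 16 | (2Z)-3-methyl-5-[(1S,2S)-1,2,3-trimethylcyclohex-3-en-1-yl]pent-2-enal | O=C/C=C(C)\CC[C@]1(C)CCC=C(C)[C@H]1C
F2 | step 16 | (2S)-6,7,8-trimethoxy-2-methyl-2-{2-[(1S,2S)-1,2,3-trimethylcyclohex-3-en-1-yl]ethyl}-2H-chromen-5-ol | COc1c(O)c2c(c(OC)c1OC)O[C@@](C)(CC[C@]1(C)CCC=C(C)[C@H]1C)C=C2
F3 | step 5 | ethyl (1R)-1,3-dimethyl-2-methylidenecyclohex-3-ene-1-carboxylate | CCOC(=O)[C@]1(C)CCC=C(C)C1=C
F4 | step 5 | [(1R)-1,3-dimethyl-2-methylidenecyclohex-3-en-1-yl]methanol | OC[C@]1(C)CCC=C(C)C1=C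
F5 | step 1 | racemic ethyl 2-methyl-3-oxo-2-(3-oxopropyl)pentanoate | CCOC(=O)C(C)(CCC=O)C(=O)CC
F6 | step 1 | racemic ethyl 4-hydroxy-1,3-dimethyl-2-oxocyclohexane-1-carboxylate | CCOC(=O)C1(C)CCC(O)C(C)C1=O
F7 | step 1 | racemic ethyl 1,3-dimethyl-2-oxocyclohex-3-ene-1-carboxylate | CCOC(=O)C1(C)CCC=C(C)C1=O
F8 | step 1 | racemic ethyl 2-hydroxy-1,2,3-trimethylcyclohex-3-ene-1-carboxylate | CCOC(=O)C1(C)CCC=C(C)C1(C)O
F9 | step 1 | racemic ethyl 1,2,3-trimethyl-4-oxocyclohex-2-ene-1-carboxylate | CCOC(=O)C1(C)CCC(=O)C(C)=C1C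
F10 | step 1 | ethyl (1S,4R)-4-hydroxy-1,2,3-trimethylcyclohex-2-ene-1-carboxylate | CCOC(=O)[C@@]1(C)CC[C@@H](O)C(C)=C1C
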